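The data were generated by integration on assumed constants; the scatter is artificial.

- Amounts were where I started: on either proposed route a J that reaches Z takes one L with it, and Sunday's and Tuesday's flasks set the same L against different charges of J.

| flask | J | L | remark | time |
|---|---|---|---|---|
| violet | 0.028 M | 0.060 M | run made earlier |  |
| ochre | 0.060 M | 0.060 M | run made earlier |  |
| Sunday's | 0.050 M | 0.0600 M |  | 1.0 h |
| Tuesday's | 0.10 M | 0.0600 M |  | 3.0 h |

- violet (time / min: Z / %, J / %): 1.50: 1.3, 101.5; 5.00: 1.2, 99.1; 8.00: 24.0, 77.3; 12.0: 45.1, 54.3; 20.0: 67.9, 34.3; 25.0: 74.5, 24.5; 30.0: 79.5, 19.7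
- ochre (time / min: Z / %, J / %): 4.00: 20.9, 80.3; 8.00: 45.1, 52.0; 12.0: 56.4, 45.1; 15.0: 61.2, 39.3; 20.0: 67.3, 33.8; 25.0: 69.6, 30.2; 30.0: 72.0, 27.9

(standard deviation of a reading: 1 percentage point)

- amounts and yields of Z count D too
- given per volume of solution although it is solid: D
- steps that have been proposed: J + L + Z -> 2 Z; J + L -> Z; D <-> Z

1. which of the two ends with the higher amount of Z, in percent of the J charged ("neither" if they lie within 2 percentage points) (Sunday's / Tuesday's / neither)
2. Z at the end, in percent of the J charged, Sunday's
3. Z at the end, in percent of the J charged, Tuesday's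

- I followed one J molecule to its fork: it met an L and became Z, or it stayed J. In the ochre run at 30.0 min, Z and J together stood at 99.9% of the J charged, so I saw no other exit.
- My first way used the charges. In Tuesday's flask they gave 60.0%; I call this the payable share, the L charged over the J charged, and it was the ceiling on Z there, with L as the limiting reagent.
- In Sunday's flask the payable share was 120%, above 100 percent, so J was what could run short and the ceiling stood at 100 percent.
- My second way used the clock. In the ochre run J and L were charged equally, and the reciprocal of the J fraction rose by about 0.0755 min⁻¹ between 8.00 min and 30.0 min, a reading that carries the scatter.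
- Scaled to Tuesday's surplus of J, that reading gave L a lifetime of 19.9 min. Tuesday's time was much longer than that lifetime and held 9.06 of them, so the clock put Z at 60.0%. This was no second height, since the clock took its height from the same charges; what it added was that Tuesday's flask had the time to reach the ceiling.
- For Sunday's flask they parted. The same rate, integrated over its time, put Z at 87.1%, lower than the ceiling. A ceiling has no time in it, so there I took the clock.
- The forecast named Sunday's, with 87% against 59.5%, and held that “L is limiting, so Z cannot exceed 60% of the J charged”. Its Tuesday figure lay lower than my 60.0%.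

- The flasks gave 88.0% for Sunday's and 60.0% for Tuesday's, so Sunday's ended higher. Tuesday's flask had 0% of its L left at 3.00 h, and at 30.0 h its Z still read 60.0%, which is the payable share 60.0% again.

    J + L + Z → 2 Z (k = 781 M⁻² min⁻¹)
    J + L → Z (k = 7.06 × 10⁻⁴ M⁻¹ min⁻¹)
    D ⇌ Z, rate k3*(cs3 - [Z]) while solid is left; crystals form when [Z] > cs3 (solubility = 1.50 mM, k = 2.56 min⁻¹)
- For the neighbour of Sunday's charged with 0.20 M of J, the payable share came to 30.0%. The computed flask gave 30.0% of Z at 1.00 h, with 0% of its L left.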